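## Compound numbers and labels

Ar = 3-methoxy-4-(4-methylbenzenesulfonyloxy)phenyl.

- 1 vanillin
- 2 O-tosylvanillin
- 3 diethyl 2-(diethoxyphosphoryl)butanedioate
- 4 diethyl (E)-arylidenesuccinate
- 5 paraconate lactone (formed in the flask)
- 6 (E,E)-bis(arylidene)succinic half-ester
- 7 diethyl (E,E)-bis(arylidene)succinate
- 8 (E,E)-diene diol
- 9 bis-epoxide (formed in the flask)
- 10 spiro-epoxy tetrahydrofuran (formed in the flask)
- 11 prinsepiol bis-tosylate
- 12 prinsepiol

Atom labels: C7/C7' are the benzylic carbons, C8/C8' the ring-fusion carbinol carbons, C9/C9' the OCH2 carbons. Ring A is C7–O–C9'–C8'–C8 and ring B is C7'–O–C9–C8–C8'.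

## Analysis of the target

Prinsepiol 12 is a C2-symmetric furofuran lignan in which two tetrahydrofuran rings (A and B) are cis-fused along the C8–C8' bond. Each benzylic carbon carries a 4-hydroxy-3-methoxyphenyl group. It has four stereocentres, (7R,7'R,8S,8'S): C8 and C8' are tertiary carbinols whose hydroxyls are necessarily cis, and at C7 and C7' each aryl group is exo, that is cis to the hydroxyl on the adjacent fusion carbon. Because of the C2 axis only two things have to be controlled: the absolute configuration of one carbinol carbon and the C7/C8 relationship. The sensitive groups are the free guaiacyl phenols (oxidation), the para-oxygenated benzylic ethers (ionisation and epimerisation in acid) and the vicinal di-tertiary diol (glycol cleavage). The difficulty is to make two adjacent, fully substituted, oxygen-bearing carbons in one absolute sense from building blocks that have no stereocentre, and to set both benzylic centres with them. The route rests on one feature: in each half, C9 (OCH2), C8 (carbinol) and C7 (benzylic C–O) form the C1–C2–C3 array of a 2,3-epoxy alcohol opened at C3. The nucleophile at C7 is the C9' oxygen of the other half, so two such units joined head to tail account for every C–O bond of the bicycle.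

## Retrosynthetic reasoning

**12 from 11 (phenol O–S bonds).** The phenols are carried as tosylates in 11. An arenesulfonate is chosen over an ether because it turns the para oxygen from a strong donor into a weak acceptor, which the key step needs (next paragraph). It also survives amide base, hydride and acid, and it is removed at the end by electron transfer without acid.

**11 from 8 (C7–O, C7'–O, C8–O and C8'–O).** Cutting the two benzylic ether bonds and reading each tertiary hydroxyl as a former epoxide oxygen leads through bis-epoxide 9 to the achiral diene diol 8. This removes both rings and all four stereocentres at once. The forward reaction must epoxidise both allylic alcohols with the same facial sense and then open each epoxide at its benzylic carbon with inversion; the intermediate after the first opening is 10. One point shapes the whole design: each hydroxymethyl group is both the catalyst handle for its own alkene and the nucleophile for the epoxide of the other half. If the first epoxide opened before the second alkene was oxidised, the catalyst would lose its handle and the second epoxidation would no longer be reagent-controlled. Bis-epoxide 9 therefore has to survive until both oxygens are in place. With a donor group on the phenol oxygen, a benzylic epoxide ionises under the titanium catalyst; with the sulfonate it should behave like a halophenyl glycidol. Ring closure is then triggered separately with a Brønsted acid after titanium is removed, because the alkoxide ligands of titanium would compete as nucleophiles at C7.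

**8 from 7 and 6 (oxidation level at C9/C9').** The diol comes from the diester 7 by hydride reduction, and 7 from the half-ester 6 by O-alkylation. The ester level is used because geometrically defined trisubstituted alkenes are most reliably made as acrylates.

**6 from 4 and 2 (C7'=C8').** A Stobbe condensation joins the second aldehyde unit. It is chosen over a plain aldol condensation because the lactone 5 makes the elimination irreversible and regiodefined, and its ring opening places the aryl group trans to the carboxyl, the E geometry that the key step translates into the exo aryl group.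

**4 from 2 and 3 (C7=C8).** A Horner–Wadsworth–Emmons olefination with the phosphonosuccinate 3 gives the first E alkene directly as the diester. This saves an esterification and avoids alkoxide base.

**2 from 1 (phenol O–S bond).** Sulfonylation of vanillin 1.

## Alternatives that were turned down

**Alternative 1: double cross-benzoin.**
- Disconnection: C7–C8 and C7'–C8'. The C8–C8' unit would come from diethyl 2,3-dioxobutanedioate A2 and each aryl–C7 unit from the silyl ether of vanillin A3.
- Forward key step: under a chiral triazolium-derived carbene, A3 acts twice as an acyl anion equivalent toward the two ketones of A2 and gives the C2-symmetric bis(aroyl) dihydroxysuccinate A1.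
- For: both tertiary carbinols and both C7–C8 bonds are made in one catalytic operation from the aldehyde. In C–C bond economy this is stronger than the chosen route, and no alkene geometry has to be controlled.
- Against: A2 is a hydrate-prone, poor acceptor. The electron-rich aldehyde A3 is a sluggish donor and its homo-benzoin competes. The second addition must be matched to the first centre to give the C2 isomer and not the meso one. The addition is reversible.
- After A1, C7 and C7' are still ketones, C9 and C9' are esters, and no ring exists. Two diastereoselective ketone reductions, two ester reductions next to tertiary alcohols and two benzylic etherifications remain.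
- Comparison: the chosen strategy sets all four centres and both rings in the step that introduces asymmetry; A1 carries only two of the four centres.

**Alternative 2: carbenoid O–H insertion and aldol.**
- Disconnection: ring A at C7–O and C7–C8. Ring B would be preformed as the hydroxymethyl furanone A6 and joined with the aryldiazoacetate A5.
- Forward key step: a dirhodium tetracarboxylate catalyst such as Rh2(OAc)4 forms the carbenoid, which inserts into the primary O–H. The ylide or enol adds to the ring ketone to give the C7-methoxycarbonyl furofuran A4.
- For: the cis ring fusion is enforced by the intramolecular aldol, and the ring closes in an unstrained mode. On both points it is stronger than the 5-endo epoxide opening of the chosen route.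
- Against: A6 already holds C7' and C8' in enantiopure form, so the hardest part of the target has to be made beforehand by a separate asymmetric synthesis. The symmetry of 12 is not used. The ester at C7 is surplus and must be removed from a fully substituted benzylic ether carbon with the correct configuration.
- Comparison: the step count is far higher; the chosen strategy sets all centres from an achiral precursor in one step.

**Alternative 3: double bridgehead hydroxylation.**
- Disconnection: only C8–O and C8'–O. The bis-lactone A8 is in principle available by oxidative dimerisation of ferulic acid A9 and silylation.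
- Forward key step: deprotonation at both ring-fusion carbons and oxidation with an N-sulfonyloxaziridine to give the dihydroxy bis-lactone A7.
- For: this is the shortest access to the skeleton. The cis fusion and exo aryl groups are already in place, and hydroxylation can only occur with retention. On step count it beats the chosen route.
- Against: the dimerisation gives a racemate and offers no handle for absolute configuration. The enolate at C8 has the acyloxy oxygen of the other lactone on its β-carbon C7, so E1cB ring opening to an arylidene carboxylate is expected to compete with oxidation. This is the same elimination the Stobbe step of the chosen route uses on purpose. Two lactone carbonyls must afterwards be reduced to CH2 next to tertiary alcohols.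
- Comparison: the chosen strategy sets the absolute configuration with a catalyst and introduces the tertiary hydroxyls as part of ring construction, without a bridgehead enolate.

Key step: step 6

## Assumptions

- The facial sense of L-(+)-tartrate is taken from (E)-2-methyl-3-phenylprop-2-en-1-ol, which gives the (2S,3S)-epoxy alcohol. The same face of each alkene of 8 leads to (S,S,S,S)-9.
- Phosphonate 3 is taken as a commercial reagent.

## Route

Step 1
Reactants: 1 vanillin (4-hydroxy-3-methoxybenzaldehyde)
Product: 2 4-formyl-2-methoxyphenyl 4-methylbenzenesulfonate
Conditions: TsCl, Et3N, DMAP (cat.), CH2Cl2, 0 °C to rt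
Reagents that add atoms: 4-methylbenzenesulfonyl chloride, Cc1ccc(S(=O)(=O)Cl)cc1
Why: O-sulfonylation of a phenol; the tosylate should withstand the later amide base, hydride and acid, and it makes the aryl ring electron-poor enough for the epoxides of step 6 to persist.

Step 2
Reactants: 2 4-formyl-2-methoxyphenyl 4-methylbenzenesulfonate; 3 diethyl 2-(diethoxyphosphoryl)butanedioate (racemic)
Product: 4 diethyl (2E)-2-(Ar-methylidene)butanedioate
Conditions: NaH (1.0 equiv), THF, 0 °C to rt
Reagents that add atoms: none
Why: Horner–Wadsworth–Emmons olefination of an aromatic aldehyde with a stabilised α-substituted phosphonate; reversible addition should favour the E alkene with the aryl group trans to the ester, and one equivalent of non-nucleophilic base leaves the sulfonate alone.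

Step 3
Reactants: 4 diethyl (2E)-2-(Ar-methylidene)butanedioate; 2 4-formyl-2-methoxyphenyl 4-methylbenzenesulfonate
Product: 6 (2E,3E)-2,3-bis(Ar-methylidene)butanedioic acid monoethyl ester, via paraconate lactone 5 (not isolated)
Conditions: LiN(iPr)2 (1.1 equiv), THF, −78 °C; then 2; −78 °C to rt; aq. HCl
Reagents that add atoms: none
Why: Stobbe condensation run on the preformed lithium enolate: aldol addition to 2, lactonisation of the aldolate onto the conjugated ester (5) and E1cB opening of 5 by the released ethoxide give the half-ester; the ring opening should place the new aryl group trans to its carboxyl (E), and the amide base at low temperature spares the sulfonates.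

Step 4
Reactants: 6 (2E,3E)-2,3-bis(Ar-methylidene)butanedioic acid monoethyl ester
Product: 7 diethyl (2E,3E)-2,3-bis(Ar-methylidene)butanedioate
Conditions: EtI, K2CO3, DMF, rt
Reagents that add atoms: iodoethane, CCI
Why: SN2 O-alkylation of the carboxylate; mild carbonate base should touch neither the aryl sulfonates nor the alkene geometry.

Step 5
Reactants: 7 diethyl (2E,3E)-2,3-bis(Ar-methylidene)butanedioate
Product: 8 (2E,3E)-2,3-bis(Ar-methylidene)butane-1,4-diol
Conditions: iBu2AlH (5 equiv), CH2Cl2, −78 to 0 °C; aq. potassium sodium tartrate
Reagents that add atoms: none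
Why: 1,2-reduction of conjugated esters to allylic alcohols by an electrophilic aluminium hydride; the alkenes and the aryl sulfonates should not be reduced at this temperature.

Step 6
Reactants: 8 (2E,3E)-2,3-bis(Ar-methylidene)butane-1,4-diol
Product: 11 (1R,3aS,4R,6aS)-1,4-bis(Ar)tetrahydro-1H,3H-furo[3,4-c]furan-3a,6a-diol (prinsepiol bis-tosylate), via bis-epoxide 9 (not isolated), via spiro-epoxy tetrahydrofuran 10 (not isolated)
Conditions: Ti(OiPr)4 (0.3 equiv), L-(+)-diisopropyl tartrate (0.36 equiv), t-BuOOH (3 equiv, isooctane), 4 Å MS, CH2Cl2, −20 °C; filter, wash with aq. tartaric acid, dry; then CSA (0.3 equiv), CH2Cl2, 0 °C to rt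
Reagents that add atoms: tert-butyl hydroperoxide, CC(C)(C)OO
Why: Each hydroxymethyl group binds to the titanium–tartrate catalyst as its alkoxide and the peroxide oxygen is delivered to the alkene face fixed by the (R,R)-tartrate, the face that gives the (2S,3S)-epoxy alcohol from (E)-2-methyl-3-phenylprop-2-en-1-ol, so that two successive Sharpless asymmetric epoxidations should give the C2-symmetric (S,S,S,S) bis-epoxide 9. Once titanium is washed out, camphorsulfonic acid protonates one oxirane and the hydroxymethyl oxygen of the other half attacks benzylic C7 from the rear, closing ring A (10) and freeing the tertiary C8 hydroxyl; the liberated C9 hydroxyl then opens the spiro-epoxide at C7' in the same way and closes ring B. The closest known reaction types are the asymmetric epoxidation of 2,3-disubstituted cinnamyl alcohols, also run twice on diene diols, and the acid-catalysed cyclisation of 4-aryl-3,4-epoxy alcohols to 2-aryl-3-hydroxytetrahydrofurans. Both rings close by 5-endo epoxide opening (the nucleophile and both oxirane carbons end in the new ring); the 4-exo alternative at C8 or C8' would make an oxetane at a fully substituted carbon and is not expected to compete. C8 and C8' are set by the tartrate (reagent control, same sense twice), C7 and C7' by the E geometry of each alkene, syn epoxidation and inversion on opening, which places each aryl group cis to the neighbouring tertiary hydroxyl, that is exo. The step needs both epoxidations to be finished before either ring closes, because each hydroxymethyl is the catalyst handle of its own alkene and the nucleophile for the other epoxide; the sulfonate-deactivated aryl rings, the low titanium loading with sieves and −20 °C are what should keep the benzylic (and, at the mono-epoxide stage, vinylic) oxiranes intact. Attack at C7 and not at C8 is secured by the benzylic position and by ring size. A bis-epoxide of mixed facial sense cannot close the second ring to a cis-fused bicycle, so it should be lost as monocyclic material and the enantiomeric purity of 11 should exceed that of a single epoxidation.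

Step 7
Reactants: 11 (1R,3aS,4R,6aS)-1,4-bis(Ar)tetrahydro-1H,3H-furo[3,4-c]furan-3a,6a-diol
Product: 12 prinsepiol, (1R,3aS,4R,6aS)-1,4-bis(4-hydroxy-3-methoxyphenyl)tetrahydro-1H,3H-furo[3,4-c]furan-3a,6a-diol
Conditions: Mg, MeOH, rt; aq. NH4Cl
Reagents that add atoms: none
Why: Reductive S–O cleavage of aryl arenesulfonates by magnesium in methanol (electron transfer) should release both phenols without acid, so the benzylic ethers, now para to a donor oxygen, are not ionised and no stereocentre is touched.

## Compound list

1 | vanillin (4-hydroxy-3-methoxybenzaldehyde) | COc1cc(C=O)ccc1O | starting material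
2 | 4-formyl-2-methoxyphenyl 4-methylbenzenesulfonate | COc1cc(C=O)ccc1OS(=O)(=O)c1ccc(C)cc1 | intermediate
3 | diethyl 2-(diethoxyphosphoryl)butanedioate (racemic) | CCOC(=O)CC(C(=O)OCC)P(=O)(OCC)OCC | starting material
4 | diethyl (2E)-2-(Ar-methylidene)butanedioate | CCOC(=O)C/C(=C\c1ccc(OS(=O)(=O)c2ccc(C)cc2)c(OC)c1)C(=O)OCC | intermediate
5 | ethyl (4E)-2-Ar-4-(Ar-methylidene)-5-oxooxolane-3-carboxylate (paraconate lactone, racemic diastereomer mixture) | CCOC(=O)C1C(c2ccc(OS(=O)(=O)c3ccc(C)cc3)c(OC)c2)OC(=O)/C1=C/c1ccc(OS(=O)(=O)c2ccc(C)cc2)c(OC)c1 | intermediate
6 | (2E,3E)-2,3-bis(Ar-methylidene)butanedioic acid monoethyl ester | COc1cc(/C=C(/C(=O)O)C(\C(=O)OCC)=C/c2ccc(OS(=O)(=O)c3ccc(C)cc3)c(OC)c2)ccc1OS(=O)(=O)c1ccc(C)cc1 | intermediate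
7 | diethyl (2E,3E)-2,3-bis(Ar-methylidene)butanedioate | COc1cc(/C=C(/C(=O)OCC)C(\C(=O)OCC)=C/c2ccc(OS(=O)(=O)c3ccc(C)cc3)c(OC)c2)ccc1OS(=O)(=O)c1ccc(C)cc1 | intermediate
8 | (2E,3E)-2,3-bis(Ar-methylidene)butane-1,4-diol | COc1cc(/C=C(/CO)C(\CO)=C/c2ccc(OS(=O)(=O)c3ccc(C)cc3)c(OC)c2)ccc1OS(=O)(=O)c1ccc(C)cc1 | intermediate
9 | [(2S,2'S,3S,3'S)-3,3'-bis(Ar)-[2,2'-bioxirane]-2,2'-diyl]dimethanol | OC[C@@]1(O[C@H]1c2ccc(OS(=O)(=O)c3ccc(C)cc3)c(OC)c2)[C@@]4(CO)O[C@H]4c5ccc(OS(=O)(=O)c6ccc(C)cc6)c(OC)c5 | intermediate
10 | (2S,3S,6R,7S)-7-(hydroxymethyl)-2,6-bis(Ar)-1,5-dioxaspiro[2.4]heptan-7-ol | COc1cc([C@H]2OC[C@@]3(O[C@H]3c4ccc(OS(=O)(=O)c5ccc(C)cc5)c(OC)c4)[C@]2(O)CO)ccc1OS(=O)(=O)c1ccc(C)cc1 | intermediate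
11 | (1R,3aS,4R,6aS)-1,4-bis(Ar)tetrahydro-1H,3H-furo[3,4-c]furan-3a,6a-diol (prinsepiol bis-tosylate) | COc1cc([C@H]2OC[C@]3(O)[C@@H](c4ccc(OS(=O)(=O)c5ccc(C)cc5)c(OC)c4)OC[C@]23O)ccc1OS(=O)(=O)c1ccc(C)cc1 | intermediate
12 | prinsepiol, (1R,3aS,4R,6aS)-1,4-bis(4-hydroxy-3-methoxyphenyl)tetrahydro-1H,3H-furo[3,4-c]furan-3a,6a-diol | COc1cc([C@H]2OC[C@]3(O)[C@@H](c4ccc(O)c(OC)c4)OC[C@]23O)ccc1O | target

## Step count and least certain steps

Total step count: 7. Longest linear sequence: 7 steps (1 → 2 → 4 → 6 → 7 → 8 → 11 → 12); aldehyde 2 enters twice.

**Step 6 (key step).** The most likely failure is ring closure before the second epoxidation. The mono-epoxide is a vinyl epoxide, and if it opens at C7 the second alkene loses its catalyst handle, so the second oxygen is no longer delivered under tartrate control. Other concerns are slowing of the catalyst by chelation of titanium to the 1,4-diol, and partial loss of inversion at C7 if the acid-promoted opening becomes cationic.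

Fallback, from 8 and back at 10: the epoxidation is stopped at one equivalent of oxidant under the same Ti(OiPr)4/L-(+)-diisopropyl tartrate catalyst to give the mono-epoxide (2Z)-2-[(2S,3S)-3-Ar-2-(hydroxymethyl)oxiran-2-yl]-3-Ar-prop-2-en-1-ol F1 (unchanged alkene geometry, aryl cis to the oxirane carbon). CSA then closes ring A on purpose to the arylidene tetrahydrofuran diol (2R,3S,4Z)-2-Ar-3-(hydroxymethyl)-4-(Ar-methylidene)oxolan-3-ol F2. The tertiary allylic hydroxyl at C8 should direct VO(acac)2/t-BuOOH to the alkene face syn to itself, which gives 10, and acid closes ring B to 11. Here C8' and C7' are set by substrate control from the centres fixed in the first epoxidation. The weak point is competing direction by the homoallylic C9 hydroxyl to the opposite face, which is why this is the reserve.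

**Step 3.** The condensation may stall at lactone 5 if the lithium ethoxide released does not complete the E1cB opening. Ethoxide may also attack a sulfonate sulfur during warming, and some Z isomer may form.

Fallback, from 2 and back at 7: Wittig olefination of 2 with ethyl bromo(triphenylphosphoranylidene)acetate should give ethyl (2Z)-3-Ar-2-bromoprop-2-enoate F3, in which the aryl group is already trans to the ester. Reductive homocoupling at the C–Br bond joins C8 to C8' with retention and gives 7 without enolate chemistry. The conditions would be half an equivalent of bis(pinacolato)diboron, PdCl2(dppf), KOAc, then aq. K3PO4, dioxane, 80 °C (Miyaura borylation followed by Suzuki coupling in one flask).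

**Step 7.** Cleavage may stop after one sulfonate, or electron transfer may begin to reduce a benzylic C–O bond once the first phenolate has formed. The phenolates are also prone to air oxidation under basic conditions.

Fallback, from 11 directly to 12: hydrolytic instead of reductive cleavage, with KOH in aqueous methanol at moderate temperature under argon. Hydroxide attacks sulfur and releases the phenolate; the exo,exo skeleton is the thermodynamic one, so a reversible quinone-methide opening should not change the configuration. No new compound is made.

## Further compounds

F1 | step 6 | (2Z)-2-[(2S,3S)-3-Ar-2-(hydroxymethyl)oxiran-2-yl]-3-Ar-prop-2-en-1-ol | OC[C@@]1(O[C@H]1c2ccc(OS(=O)(=O)c3ccc(C)cc3)c(OC)c2)/C(CO)=C\c4ccc(OS(=O)(=O)c5ccc(C)cc5)c(OC)c4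
F2 | step 6 | (2R,3S,4Z)-2-Ar-3-(hydroxymethyl)-4-(Ar-methylidene)oxolan-3-ol | COc1cc([C@H]2OC/C(=C/c3ccc(OS(=O)(=O)c4ccc(C)cc4)c(OC)c3)[C@]2(O)CO)ccc1OS(=O)(=O)c1ccc(C)cc1
F3 | step 3 | ethyl (2Z)-3-Ar-2-bromoprop-2-enoate | CCOC(=O)/C(Br)=C/c1ccc(OS(=O)(=O)c2ccc(C)cc2)c(OC)c1
F0 | step 7 | none | none
A1 | alternative 1 | diethyl (2R,3R)-2,3-bis[4-(tert-butyldimethylsilyloxy)-3-methoxybenzoyl]-2,3-dihydroxybutanedioate | COc1cc(C(=O)[C@@](O)(C(=O)OCC)[C@](O)(C(=O)OCC)C(=O)c2ccc(O[Si](C)(C)C(C)(C)C)c(OC)c2)ccc1O[Si](C)(C)C(C)(C)C
A2 | alternative 1 | diethyl 2,3-dioxobutanedioate | CCOC(=O)C(=O)C(=O)C(=O)OCC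
A3 | alternative 1 | 4-(tert-butyldimethylsilyloxy)-3-methoxybenzaldehyde | COc1cc(C=O)ccc1O[Si](C)(C)C(C)(C)C
A4 | alternative 2 | methyl 1,4-bis[4-(tert-butyldimethylsilyloxy)-3-methoxyphenyl]-6a-hydroxy-3a-(triethylsilyloxy)tetrahydro-1H,3H-furo[3,4-c]furan-1-carboxylate | COc1cc([C@@]2(C(=O)OC)OC[C@]3(O[Si](CC)(CC)CC)[C@@H](c4ccc(O[Si](C)(C)C(C)(C)C)c(OC)c4)OC[C@]23O)ccc1O[Si](C)(C)C(C)(C)C
A5 | alternative 2 | methyl 2-[4-(tert-butyldimethylsilyloxy)-3-methoxyphenyl]-2-diazoacetate | COC(=O)C(=[N+]=[N-])c1ccc(O[Si](C)(C)C(C)(C)C)c(OC)c1
A6 | alternative 2 | 5-[4-(tert-butyldimethylsilyloxy)-3-methoxyphenyl]-4-(hydroxymethyl)-4-(triethylsilyloxy)oxolan-3-one | OC[C@]1(O[Si](CC)(CC)CC)[C@@H](c2ccc(O[Si](C)(C)C(C)(C)C)c(OC)c2)OCC1=O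
A7 | alternative 3 | 3,6-bis[4-(tert-butyldimethylsilyloxy)-3-methoxyphenyl]-3a,6a-dihydroxytetrahydro-1H,3H-furo[3,4-c]furan-1,4-dione | COc1cc([C@H]2OC(=O)[C@]3(O)[C@@H](c4ccc(O[Si](C)(C)C(C)(C)C)c(OC)c4)OC(=O)[C@]23O)ccc1O[Si](C)(C)C(C)(C)C
A8 | alternative 3 | 3,6-bis[4-(tert-butyldimethylsilyloxy)-3-methoxyphenyl]tetrahydro-1H,3H-furo[3,4-c]furan-1,4-dione | COc1cc([C@H]2OC(=O)[C@@H]3[C@@H](c4ccc(O[Si](C)(C)C(C)(C)C)c(OC)c4)OC(=O)[C@H]23)ccc1O[Si](C)(C)C(C)(C)C
A9 | alternative 3 | ferulic acid, (E)-3-(4-hydroxy-3-methoxyphenyl)prop-2-enoic acid | COc1cc(/C=C/C(=O)O)ccc1O
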